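**Retrosynthetic overview** (gibberellane numbering)

1. The strategy rests on C6 (which carries the C7 carboxyl) and quaternary C8 being neighbours in ring B (C5, C6, C8, C9, C10), while C8 is also the far end of the allyl unit C13–C14=C8 inside ring C (C8, C9, C11–C14). The C6–C8 bond is therefore the σ-bond of a [3,3] shift of a C7–O–C13 ester.
2. Ring D is closed last (C13–C16) by a gold-catalysed Conia-ene reaction of the C12 silyl enol ether with the C8 propargyl group; C20 is then oxidised and the C7 and C19 methyl esters are cleaved.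
3. Ring B comes from the Ireland–Claisen ring contraction of the nine-membered C13–O–C7 lactone that bridges rings A and C. It sets C8 but must give C6 epimeric; a base equilibration corrects C6.
4. The lactone comes from a C13-hydroxy C7-acid whose ring C is shaped from a C8 ketone: enone formation, propargyl addition, oxidative 1,3-transposition, Luche reduction.
5. Rings A and C are made separately and joined at C9–C10 by a Ueno–Stork radical cyclisation through a C20 acetal tether to the C8 carbinol. Ring order: A and C, then B, then D.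

Key step: step 21

Remark: the target is drawn as the open aldehyde diacid, although the C20 aldehyde and the C19 acid may equilibrate with their lactol.
Remark: enone 1 and enal 4 are taken as purchased materials.

**Route**

Step 1
Reactants: 1 1,4-dioxaspiro[4.5]dec-6-en-8-one
Product: 2 (S)-1,4-dioxaspiro[4.5]dec-6-en-8-ol
Conditions: (R)-2-methyl-CBS-oxazaborolidine (10 mol%), catecholborane, toluene, −78 °C; aq NaOH work-up
Reagents that add atoms: none
Why: Corey–Bakshi–Shibata reduction in which the alkene arm of the enone acts as the large group, so the (R)-catalyst should deliver hydride to the face that gives the (S)-carbinol; this C8–O centre later dictates C9.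

Step 2
Reactants: 3 tert-butyl 3-oxobutanoate; 4 methyl (E)-4-oxobut-2-enoate
Product: 6 methyl (S)-5-oxocyclohex-3-ene-1-carboxylate, via keto aldehyde 5 (not isolated)
Conditions: (R)-2-[diphenyl(trimethylsilyloxy)methyl]pyrrolidine (10 mol%), toluene, 0 °C to rt; then TsOH·H2O (20 mol%), 80 °C
Reagents that add atoms: none
Why: Iminium-catalysed Michael addition of the β-keto ester to the enal, then acid-promoted intramolecular aldol condensation with tert-butyl ester cleavage and decarboxylation (organocatalytic Robinson-type cyclohexenone synthesis); the prolinol ether shields one face of the iminium ion and so sets C4, the catalyst enantiomer being the one chosen to give the (S)-ester.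

Step 3
Reactants: 6 methyl (S)-5-oxocyclohex-3-ene-1-carboxylate
Product: 7 methyl (1S,6R)-5-oxo-6-(prop-2-en-1-yl)cyclohex-3-ene-1-carboxylate
Conditions: LiN(iPr)2, THF, −78 °C; allyl bromide, −78 to −20 °C
Reagents that add atoms: allyl bromide C=CCBr
Why: Kinetic α′-enolate alkylation of the cyclohexenone: allyl bromide attacks the enolate face opposite the adjacent C4 ester, so C5 is set trans to C4.

Step 4
Reactants: 7 methyl (1S,6R)-5-oxo-6-(prop-2-en-1-yl)cyclohex-3-ene-1-carboxylate
Product: 8 methyl (1S,2R)-3-oxo-2-(prop-2-en-1-yl)cyclohexane-1-carboxylate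
Conditions: K[(s-Bu)3BH], THF, −78 °C; aq NH4Cl
Reagents that add atoms: none
Why: Conjugate (1,4) hydride reduction of a β-unsubstituted cyclohexenone by the hindered borohydride, which spares the isolated alkene and the ester and creates no stereocentre.

Step 5
Reactants: 8 methyl (1S,2R)-3-oxo-2-(prop-2-en-1-yl)cyclohexane-1-carboxylate
Product: 9 methyl (1S,2R)-3-[(benzyloxy)methylidene]-2-(prop-2-en-1-yl)cyclohexane-1-carboxylate (E/Z mixture)
Conditions: BnOCH2PPh3Cl, KN(SiMe3)2, THF, 0 °C to rt
Reagents that add atoms: (benzyloxymethyl)triphenylphosphonium chloride [Cl-].c1ccccc1COC[P+](c1ccccc1)(c1ccccc1)c1ccccc1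
Why: Wittig alkoxymethylenation of the C10 ketone installs C20 as an enol ether at the aldehyde oxidation level; the alkene geometry is irrelevant because C10 later becomes a radical.

Step 6
Reactants: 9 methyl (1S,2R)-3-[(benzyloxy)methylidene]-2-(prop-2-en-1-yl)cyclohexane-1-carboxylate
Product: 10 methyl (1R,2S)-3-[(benzyloxy)methylidene]-1-methyl-2-(prop-2-en-1-yl)cyclohexane-1-carboxylate
Conditions: LiN(iPr)2, THF, −78 °C; MeI, −78 to 0 °C
Reagents that add atoms: iodomethane CI
Why: Ester enolate alkylation: allylic strain against the planar C4 enolate holds the C5 allyl group pseudoaxial and iodomethane attacks the opposite face, which sets the C4 quaternary centre with the ester cis to the C5 arm.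

Step 7
Reactants: 10 methyl (1R,2S)-3-[(benzyloxy)methylidene]-1-methyl-2-(prop-2-en-1-yl)cyclohexane-1-carboxylate; 2 (S)-1,4-dioxaspiro[4.5]dec-6-en-8-ol
Product: 11 C10-bromo C20 mixed acetal (C20 bears OBn and the C8 oxygen of ring C; mixture at C10 and C20)
Conditions: N-bromosuccinimide, 2,6-lutidine (cat.), CH2Cl2, −40 to 0 °C
Reagents that add atoms: N-bromosuccinimide O=C1CCC(=O)N1Br
Why: Bromoacetalisation of the enol ether (first half of a Ueno–Stork sequence): the bromonium ion forms at C10 and carbinol 2 traps the C20 oxocarbenium ion; the C10 and C20 centres form as mixtures, which does no harm since C10 becomes a planar radical and C20 is reduced later.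

Step 8
Reactants: 11 C10-bromo C20 mixed acetal
Product: 12 spiro acetal (oxolane C10–C20–O–C8–C9, spiro at C10 of ring A and cis-fused to ring C; mixture at C20)
Conditions: Bu3SnH (slow addition), AIBN (cat.), benzene, 80 °C
Reagents that add atoms: none
Why: Ueno–Stork radical cyclisation (5-exo-trig): the tertiary C10 radical must add to C9 on the ring C face of the C8–O tether (cis-fused oxolane), which sets C9 from the CBS centre, and the new bond enters ring A equatorially, away from the axial C19 ester and the C5 arm, which sets the quaternary C10.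

Step 9
Reactants: 12 spiro acetal
Product: 13 spiro acetal with the C5 arm as CH2CO2Me (C6–C7)
Conditions: O3, NaOH (2.5 M in MeOH), CH2Cl2, −78 °C
Reagents that add atoms: ozone [O-][O+]=O; methanol CO
Why: Ozonolysis in methanolic NaOH (direct oxidative cleavage of a terminal alkene to a methyl ester) turns the allyl group, the only alkene present, into the C6–C7 ester arm.

Step 10
Reactants: 13 spiro acetal diester
Product: 14 C20 lactol
Conditions: H2 (1 atm), 10% Pd/C, EtOAc, rt
Reagents that add atoms: none
Why: Catalytic hydrogenolysis of the benzyl acetal under neutral conditions frees the C20 lactol and leaves the C12 dioxolane and both esters intact.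

Step 11
Reactants: 14 C20 lactol
Product: 15 C20,C8-diol
Conditions: NaBH4, EtOH, −20 °C; AcOH quench
Reagents that add atoms: none
Why: Borohydride reduction of the lactol through its open hydroxy aldehyde gives the C20 primary alcohol and frees the C8 carbinol; the cold, quickly neutralised medium is meant to keep the C20 alkoxide from lactonising onto the 1,3-diaxial C19 ester.

Step 12
Reactants: 15 C20,C8-diol
Product: 16 C20 tert-butyldimethylsilyl ether with free C8–OH
Conditions: t-BuMe2SiCl, imidazole, CH2Cl2, 0 °C
Reagents that add atoms: tert-butyldimethylsilyl chloride CC(C)(C)[Si](C)(C)Cl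
Why: Selective silylation of the primary C20 alcohol in the presence of the hindered secondary C8 alcohol (steric differentiation).

Step 13
Reactants: 16 C20 silyl ether C8 alcohol
Product: 17 C8 ketone
Conditions: Dess–Martin periodinane, NaHCO3, CH2Cl2, 0 °C to rt
Reagents that add atoms: none
Why: Dess–Martin oxidation of the secondary C8 alcohol to the ketone under buffered conditions that do not epimerise C9.

Step 14
Reactants: 17 C8 ketone
Product: 18 C8 trimethylsilyl enol ether (C8=C14)
Conditions: LiN(iPr)2, Me3SiCl, THF, −78 °C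
Reagents that add atoms: chlorotrimethylsilane C[Si](C)(C)Cl
Why: Kinetic deprotonation with in situ silylation gives the less substituted silyl enol ether, because the C9 methine next to quaternary C10 is too hindered to compete and the ketone is more acidic than the ester.

Step 15
Reactants: 18 C8 silyl enol ether
Product: 19 C8 enone (C14=C13)
Conditions: Pd(OAc)2 (1.1 equiv), MeCN, rt
Reagents that add atoms: none
Why: Saegusa–Ito oxidation of the silyl enol ether gives the C8 enone with the alkene at C14=C13.

Step 16
Reactants: 19 C8 enone; 20 3-bromo-1-(trimethylsilyl)prop-1-yne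
Product: 21 C8 tertiary carbinol bearing CH2C≡CSiMe3 (mixture at C8)
Conditions: Zn dust, THF, 0 °C to rt; aq NH4Cl
Reagents that add atoms: none
Why: Barbier-type 1,2-addition of the allenylzinc reagent formed from 20 gives the homopropargylic tertiary alcohol (the silyl group steers SE2′ delivery of the propargyl isomer); the C8 configuration is irrelevant because the centre becomes sp2 in the next step.

Step 17
Reactants: 21 C8 tertiary carbinol
Product: 22 C13 enone (C14=C8, propargyl on C8)
Conditions: pyridinium chlorochromate (C5H5NH)[CrO3Cl], NaOAc, 4 Å sieves, CH2Cl2, rt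
Reagents that add atoms: pyridinium chlorochromate [O-][Cr](=O)(=O)Cl.c1cc[nH+]cc1
Why: Babler–Dauben oxidative 1,3-transposition: the chromate ester of the tertiary allylic alcohol shifts [3,3] to C13 and is oxidised there, giving the β-propargyl enone with the alkene at C8=C14.

Step 18
Reactants: 22 C13 enone
Product: 23 C13 carbinol (13-OH cis to the C9–C10 bond), C7 methyl ester
Conditions: NaBH4, CeCl3·7H2O, MeOH, −78 °C
Reagents that add atoms: none
Why: Luche 1,2-reduction: allylic 1,2-strain with the C8 propargyl group holds the bulky C9 substituent pseudoaxial and hydride adds to the carbonyl from the opposite face, which should set the C13 carbinol cis to the C9–C10 bond.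

Step 19
Reactants: 23 C13 hydroxy diester
Product: 24 C13 hydroxy C7 acid
Conditions: Me3SnOH, 1,2-dichloroethane, 80 °C; aq KHSO4
Reagents that add atoms: trimethyltin hydroxide C[Sn](C)(C)O
Why: Trimethyltin hydroxide hydrolysis selects the unhindered C7 methyl ester over the neopentyl, axial C19 ester and spares the alkynylsilane.

Step 20
Reactants: 24 C13 hydroxy C7 acid
Product: 26 nine-membered C13–O–C7 lactone bridging rings A and C, via mixed anhydride 25 (not isolated)
Conditions: 2,4,6-trichlorobenzoyl chloride, Et3N, THF, rt; then slow addition to DMAP, toluene, 100 °C (high dilution)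
Reagents that add atoms: none
Why: Yamaguchi macrolactonisation at high dilution: the C13 hydroxyl lies on the same face of ring C as the C9 arm that carries the acid, so the mixed anhydride can close the nine-membered lactone as a 1,4-bridge over ring C.

Step 21
Reactants: 26 nine-membered C13–O–C7 lactone
Product: 29 ring A/B/C acid with C13=C14 alkene (6-epi), via silyl ketene acetal 27 (not isolated), via silyl ester 28 (not isolated)
Conditions: LiN(iPr)2, t-BuMe2SiCl, HMPA, THF, −78 °C; then toluene, 100 °C; then AcOH/H2O/THF, rt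
Reagents that add atoms: none
Why: Proposed new method: LiN(iPr)2 removes a C6 proton of lactone 26 (the C19 ester has no α-hydrogen) and the silyl chloride traps the enolate as ketene acetal 27, whose C6=C7 bond is held ring-cis; on heating, the unit C6=C7–O–C13–C14=C8 undergoes a concerted [3,3]-sigmatropic shift through a boat-like six-centre array in which C6 bonds to C8 while the C13–O bond breaks and the alkene moves to C13=C14. The closest known reaction is the Ireland–Claisen ring contraction of medium-ring allylic lactones to cis-2-alkenylcycloalkanecarboxylic acids; what is untested is a lactone that bridges the 1,4-positions of a cyclohexene, so that the allyl unit lies in a second ring. Ring B (C5, C6, C8, C9, C10) closes by this transannular bond formation, a formal 5-exo attack of C6 on the C8 terminus that contracts the nine-membered ring to five. The C8 quaternary centre is controlled by suprafacial transfer from C13: C6 can reach C8 only on the ring C face that bears the C13–O bond, which is also the face of the C9–C10 bond, so rings B and C become cis-fused with the propargyl group on the other face. C6 is controlled by the ring-enforced ketene acetal geometry and the boat array, which place C7 cis to C14, that is, the C6 epimer of the natural configuration; this is the expected outcome and step 23 corrects it. The step needs the rearrangement to outrun C-silylation and elimination of the enolate, and the bridged lactone secures this because it already holds C6 above C8 on the correct face.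

Step 22
Reactants: 29 6-epi ring A/B/C acid
Product: 30 6-epi C7,C19 dimethyl ester
Conditions: Me3SiCHN2, MeOH/toluene, 0 °C
Reagents that add atoms: (trimethylsilyl)diazomethane C[Si](C)(C)C=[N+]=[N-]
Why: Esterification of the C7 acid by diazoalkane O-alkylation under neutral conditions.

Step 23
Reactants: 30 6-epi dimethyl ester
Product: 31 dimethyl ester with natural C6 configuration and terminal alkyne
Conditions: NaOMe, MeOH, 65 °C
Reagents that add atoms: none
Why: Base-mediated epimerisation through the C7 ester enolate moves the ester from the crowded face shared with C4 and C14 to the face of H5 (thermodynamic control, natural C6), and methoxide at the same time cleaves the alkynyl C–Si bond to free the terminal alkyne needed for ring D.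

Step 24
Reactants: 31 dimethyl ester, terminal alkyne, C12 dioxolane
Product: 32 C12 ketone (C13=C14 enone)
Conditions: pyridinium p-toluenesulfonate, acetone/H2O, 50 °C
Reagents that add atoms: water O
Why: Mild acid-catalysed hydrolysis of the allylic dioxolane gives the conjugated C12 ketone while the hindered silyl ether survives.

Step 25
Reactants: 32 C13=C14 enone
Product: 33 C12 tert-butyldimethylsilyl enol ether (C12=C13)
Conditions: Li[(s-Bu)3BH], THF, −78 °C; then t-BuMe2SiOTf, −78 to 0 °C
Reagents that add atoms: tert-butyldimethylsilyl trifluoromethanesulfonate CC(C)(C)[Si](C)(C)OS(=O)(=O)C(F)(F)F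
Why: Conjugate hydride reduction gives the C12–C13 enolate regiospecifically, and O-silylation traps it as the silyl enol ether before it can equilibrate towards C11.

Step 26
Reactants: 33 C12 silyl enol ether
Product: 34 tetracyclic C12 ketone with C16=C17 methylene, C20 silyl ether, dimethyl ester
Conditions: Ph3PAuNTf2 (5 mol%), CH2Cl2/MeOH 10:1, rt
Reagents that add atoms: none
Why: Gold-catalysed Conia-ene-type carbocyclisation: the cationic gold complex activates the terminal alkyne and C13 of the silyl enol ether attacks C16 in a 5-exo-dig mode, closing ring D with the exocyclic methylene; the C13 configuration is fixed by the bridge geometry of the bicyclo[3.2.1]octane.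

Step 27
Reactants: 34 tetracyclic ketone, C20 silyl ether
Product: 35 C20 alcohol
Conditions: HF·pyridine, pyridine, THF, 0 °C
Reagents that add atoms: none
Why: Fluoride cleavage of the silyl ether under buffered, non-basic conditions, so that no C20 alkoxide forms that could lactonise onto the C19 ester.

Step 28
Reactants: 35 C20 alcohol
Product: 36 C20 aldehyde dimethyl ester
Conditions: Dess–Martin periodinane, NaHCO3, CH2Cl2, 0 °C (directly on crude 35)
Reagents that add atoms: none
Why: Dess–Martin oxidation of the neopentyl primary alcohol to the non-enolisable C20 aldehyde.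

Step 29
Reactants: 36 C20 aldehyde dimethyl ester
Product: 37 target CNP0412196.1
Conditions: LiSPr, HMPA, rt; cold dilute aq HCl work-up
Reagents that add atoms: none
Why: SN2 dealkylation of both methyl esters by thiolate at the methyl carbons, which avoids attack at the hindered C19 carbonyl and does not touch the C6 centre.

**Compound list**

1 | 1,4-dioxaspiro[4.5]dec-6-en-8-one | O=C1C=CC2(CC1)OCCO2 | starting material
2 | (S)-1,4-dioxaspiro[4.5]dec-6-en-8-ol (ring C carbinol, C8–OH) | O[C@H]1CCC2(OCCO2)C=C1 | intermediate
3 | tert-butyl 3-oxobutanoate | CC(=O)CC(=O)OC(C)(C)C | starting material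
4 | methyl (E)-4-oxobut-2-enoate | COC(=O)/C=C/C=O | starting material
5 | tert-butyl (3S)-2-acetyl-3-(methoxycarbonyl)-5-oxopentanoate (mixture at C2) | COC(=O)[C@@H](CC=O)C(C(C)=O)C(=O)OC(C)(C)C | intermediate
6 | methyl (S)-5-oxocyclohex-3-ene-1-carboxylate | COC(=O)[C@@H]1CC(=O)C=CC1 | intermediate
7 | methyl (1S,6R)-5-oxo-6-(prop-2-en-1-yl)cyclohex-3-ene-1-carboxylate | COC(=O)[C@H]1CC=CC(=O)[C@@H]1CC=C | intermediate
8 | methyl (1S,2R)-3-oxo-2-(prop-2-en-1-yl)cyclohexane-1-carboxylate | COC(=O)[C@H]1CCCC(=O)[C@@H]1CC=C | intermediate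
9 | methyl (1S,2R)-3-[(benzyloxy)methylidene]-2-(prop-2-en-1-yl)cyclohexane-1-carboxylate (E/Z mixture) | COC(=O)[C@H]1CCCC(=COCc2ccccc2)[C@@H]1CC=C | intermediate
10 | methyl (1R,2S)-3-[(benzyloxy)methylidene]-1-methyl-2-(prop-2-en-1-yl)cyclohexane-1-carboxylate (ester cis to allyl) | COC(=O)[C@]1(C)CCCC(=COCc2ccccc2)[C@@H]1CC=C | intermediate
11 | bromo acetal: ring A of 10 with Br on C10 and C20 as CH(OBn)–O–C8 of ring C (mixture at C10 and C20) | COC(=O)[C@]1(C)CCCC(Br)(C(OCc2ccccc2)O[C@H]2CCC3(OCCO3)C=C2)[C@@H]1CC=C | intermediate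
12 | spiro acetal: 2-(benzyloxy)oxolane (C20, O, C8, C9) spiro at C10 and cis-fused to ring C; C4, C5, C9, C10 as in the target; C5 allyl (mixture at C20) | COC(=O)[C@]1(C)CCC[C@]2(C(OCc3ccccc3)O[C@H]4CCC5(OCCO5)C[C@H]42)[C@@H]1CC=C | intermediate
13 | spiro acetal with C5 CH2CO2Me arm | COC(=O)[C@]1(C)CCC[C@]2(C(OCc3ccccc3)O[C@H]4CCC5(OCCO5)C[C@H]42)[C@@H]1CC(=O)OC | intermediate
14 | C20 lactol | COC(=O)[C@]1(C)CCC[C@]2(C(O)O[C@H]3CCC4(OCCO4)C[C@H]32)[C@@H]1CC(=O)OC | intermediate
15 | C20,C8-diol (C9–C10 bond joins rings A and C) | COC(=O)[C@]1(C)CCC[C@@](CO)([C@@H]2CC3(OCCO3)CC[C@@H]2O)[C@@H]1CC(=O)OC | intermediate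
16 | C20 tert-butyldimethylsilyl ether, C8 alcohol | COC(=O)[C@]1(C)CCC[C@@](CO[Si](C)(C)C(C)(C)C)([C@@H]2CC3(OCCO3)CC[C@@H]2O)[C@@H]1CC(=O)OC | intermediate
17 | C8 ketone | COC(=O)[C@]1(C)CCC[C@@](CO[Si](C)(C)C(C)(C)C)([C@@H]2CC3(OCCO3)CCC2=O)[C@@H]1CC(=O)OC | intermediate
18 | C8 trimethylsilyl enol ether (C8=C14) | COC(=O)[C@]1(C)CCC[C@@](CO[Si](C)(C)C(C)(C)C)([C@@H]2CC3(OCCO3)CC=C2O[Si](C)(C)C)[C@@H]1CC(=O)OC | intermediate
19 | C8 enone (C14=C13) | COC(=O)[C@]1(C)CCC[C@@](CO[Si](C)(C)C(C)(C)C)([C@@H]2CC3(OCCO3)C=CC2=O)[C@@H]1CC(=O)OC | intermediate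
20 | 3-bromo-1-(trimethylsilyl)prop-1-yne | C[Si](C)(C)C#CCBr | starting material
21 | C8 tertiary carbinol with CH2C≡CSiMe3 (mixture at C8) | COC(=O)[C@]1(C)CCC[C@@](CO[Si](C)(C)C(C)(C)C)([C@@H]2CC3(OCCO3)C=CC2(O)CC#C[Si](C)(C)C)[C@@H]1CC(=O)OC | intermediate
22 | C13 enone (C14=C8) | COC(=O)[C@]1(C)CCC[C@@](CO[Si](C)(C)C(C)(C)C)([C@@H]2CC3(OCCO3)C(=O)C=C2CC#C[Si](C)(C)C)[C@@H]1CC(=O)OC | intermediate
23 | C13 carbinol (OH cis to C9–C10), C7 methyl ester | COC(=O)[C@]1(C)CCC[C@@](CO[Si](C)(C)C(C)(C)C)([C@@H]2CC3(OCCO3)[C@H](O)C=C2CC#C[Si](C)(C)C)[C@@H]1CC(=O)OC | intermediate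
24 | C13 hydroxy C7 acid | COC(=O)[C@]1(C)CCC[C@@](CO[Si](C)(C)C(C)(C)C)([C@@H]2CC3(OCCO3)[C@H](O)C=C2CC#C[Si](C)(C)C)[C@@H]1CC(=O)O | intermediate
25 | C7 mixed anhydride with 2,4,6-trichlorobenzoic acid | COC(=O)[C@]1(C)CCC[C@@](CO[Si](C)(C)C(C)(C)C)([C@@H]2CC3(OCCO3)[C@H](O)C=C2CC#C[Si](C)(C)C)[C@@H]1CC(=O)OC(=O)c1c(Cl)cc(Cl)cc1Cl | intermediate
26 | nine-membered C13–O–C7 lactone bridging rings A and C | C[Si](C)(C)C#CCC1=C[C@H]2OC(=O)C[C@@H]3[C@](C)(C(=O)OC)CCC[C@@]3(CO[Si](C)(C)C(C)(C)C)[C@@H]1CC24OCCO4 | intermediate
27 | silyl ketene acetal of 26 (C6=C7 ring-cis) | C[Si](C)(C)C#CCC1=C[C@H]2O/C(O[Si](C)(C)C(C)(C)C)=C\[C@@H]3[C@](C)(C(=O)OC)CCC[C@@]3(CO[Si](C)(C)C(C)(C)C)[C@@H]1CC24OCCO4 | intermediate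
28 | tert-butyldimethylsilyl ester of 29 | C[Si](C)(C)C#CC[C@]23C=CC4(OCCO4)C[C@H]2[C@]1(CO[Si](C)(C)C(C)(C)C)CCC[C@@](C)(C(=O)OC)[C@H]1[C@H]3C(=O)O[Si](C)(C)C(C)(C)C | intermediate
29 | ring A/B/C acid with C13=C14 alkene, C7 cis to C14 (6-epi) | C[Si](C)(C)C#CC[C@]23C=CC4(OCCO4)C[C@H]2[C@]1(CO[Si](C)(C)C(C)(C)C)CCC[C@@](C)(C(=O)OC)[C@H]1[C@H]3C(=O)O | intermediate
30 | 6-epi C7,C19 dimethyl ester | C[Si](C)(C)C#CC[C@]23C=CC4(OCCO4)C[C@H]2[C@]1(CO[Si](C)(C)C(C)(C)C)CCC[C@@](C)(C(=O)OC)[C@H]1[C@H]3C(=O)OC | intermediate
31 | dimethyl ester with natural C6, terminal alkyne | C#CC[C@]23C=CC4(OCCO4)C[C@H]2[C@]1(CO[Si](C)(C)C(C)(C)C)CCC[C@@](C)(C(=O)OC)[C@H]1[C@@H]3C(=O)OC | intermediate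
32 | C12 ketone, C13=C14 enone | C#CC[C@]23C=CC(=O)C[C@H]2[C@]1(CO[Si](C)(C)C(C)(C)C)CCC[C@@](C)(C(=O)OC)[C@H]1[C@@H]3C(=O)OC | intermediate
33 | C12 tert-butyldimethylsilyl enol ether (C12=C13) | C#CC[C@]23CC=C(O[Si](C)(C)C(C)(C)C)C[C@H]2[C@]1(CO[Si](C)(C)C(C)(C)C)CCC[C@@](C)(C(=O)OC)[C@H]1[C@@H]3C(=O)OC | intermediate
34 | tetracyclic C12 ketone, C20 silyl ether, dimethyl ester | C=C1C[C@]23C[C@H]1C(=O)C[C@H]2[C@]1(CO[Si](C)(C)C(C)(C)C)CCC[C@@](C)(C(=O)OC)[C@H]1[C@@H]3C(=O)OC | intermediate
35 | C20 alcohol dimethyl ester | C=C1C[C@]23C[C@H]1C(=O)C[C@H]2[C@]1(CO)CCC[C@@](C)(C(=O)OC)[C@H]1[C@@H]3C(=O)OC | intermediate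
36 | C20 aldehyde dimethyl ester | C=C1C[C@]23C[C@H]1C(=O)C[C@H]2[C@]1(C=O)CCC[C@@](C)(C(=O)OC)[C@H]1[C@@H]3C(=O)OC | intermediate
37 | CNP0412196.1 (12-oxo C20-aldehyde gibberellin 7,19-dioic acid) | C=C1C[C@]23C[C@H]1C(=O)C[C@H]2[C@]1(C=O)CCC[C@@](C)(C(=O)O)[C@H]1[C@@H]3C(=O)O | target

**Totals**

Total step count: 29. Longest linear sequence: 28 steps (steps 2 to 29, from 3 and 4 to 37); step 1 is the only step off this line.

**Steps most likely to fail**

1. Step 21 (proposed new method). The bridged ketene acetal may not reach the boat-like geometry, so that C-silylation of the enolate, elimination, or simple return of the lactone on work-up outruns the [3,3] shift. The fallback uses known chemistry and sets out from hydroxy diester 23. Appel chlorination with inversion (PPh3, N-chlorosuccinimide, CH2Cl2, 0 °C) gives the C13 allylic chloride F1, with chlorine trans to the C9–C10 bond. KN(SiMe3)2 in THF (−78 to 0 °C) then forms the C7 ester enolate, which closes ring B by an intramolecular anti-SN2′ alkylation: C6 attacks C8 on the face of the C9 arm while chloride leaves C13 from the other face. This should give 30 together with its C6 epimer F2; both go into step 23, which converges them on 31. The fallback comes back to the route at 30.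

2. Step 20. Intermolecular acylation (oligomer formation) may outrun closure of the strained nine-membered bridged ring. The fallback changes the bond-forming event from acyl activation to allylic substitution and sets out from hydroxy acid 24. Acetylation (Ac2O, pyridine, DMAP; aqueous work-up) gives the C13 acetoxy acid F3. Pd(PPh3)4 with Et3N in THF at high dilution (60 °C) ionises the acetate to a π-allyl complex of palladium, and the carboxylate attacks C13 anti to the metal. The two inversions amount to retention, so the C13–O bond re-forms on the face of the C9 arm. The fallback comes back to the route at lactone 26.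

3. Step 29. The thiolate may add to the aldehyde irreversibly or fail to cleave the hindered C19 ester while other groups degrade. The fallback changes the order of the end game and sets out from 34. LiSPr in HMPA cleaves both methyl esters while C20 is still a silyl ether, giving the diacid silyl ether F4. Bu4NF in THF then frees the 20-hydroxy diacid F5 as its carboxylate salt, which cannot lactonise under base. Buffered Dess–Martin oxidation (NaHCO3, CH2Cl2) and acidification lead to 37, where the fallback comes back to the route.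

**Further compounds**

F1 | step 21 | C13 allylic chloride of 23 (Cl trans to C9–C10) | COC(=O)[C@]1(C)CCC[C@@](CO[Si](C)(C)C(C)(C)C)([C@@H]2CC3(OCCO3)[C@@H](Cl)C=C2CC#C[Si](C)(C)C)[C@@H]1CC(=O)OC
F2 | step 21 | C6 epimer of 30 (natural C6, silylated alkyne) | C[Si](C)(C)C#CC[C@]23C=CC4(OCCO4)C[C@H]2[C@]1(CO[Si](C)(C)C(C)(C)C)CCC[C@@](C)(C(=O)OC)[C@H]1[C@@H]3C(=O)OC
F3 | step 20 | C13 acetate of hydroxy acid 24 | COC(=O)[C@]1(C)CCC[C@@](CO[Si](C)(C)C(C)(C)C)([C@@H]2CC3(OCCO3)[C@H](OC(C)=O)C=C2CC#C[Si](C)(C)C)[C@@H]1CC(=O)O
F4 | step 29 | C7,C19 diacid of 34 (C20 silyl ether) | C=C1C[C@]23C[C@H]1C(=O)C[C@H]2[C@]1(CO[Si](C)(C)C(C)(C)C)CCC[C@@](C)(C(=O)O)[C@H]1[C@@H]3C(=O)O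
F5 | step 29 | 20-hydroxy C7,C19 diacid | C=C1C[C@]23C[C@H]1C(=O)C[C@H]2[C@]1(CO)CCC[C@@](C)(C(=O)O)[C@H]1[C@@H]3C(=O)O
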